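Read the flask by the substrate left, not by the target made. Its clock k is ln(1/fraction of substrate left)/t, with each percent of target counted as substrate gone: a pseudo-first-order constant that stays level in time if the substrate enters to the first power and the rest of the rate holds still.

| flask | substrate | reagent | free catalyst | remark |
|---|---|---|---|---|
| autumn | 0.010 M | 1.5 equiv | 0.21 mol% | run made earlier |
| summer | 0.010 M | 1.5 equiv | 0.33 mol% | run made earlier |
| noon | 0.015 M | 1.5 equiv | 0.15 mol% | run made earlier |
| flask | 0.010 M | 1.50 equiv | 0.15 mol% |  |

| run | time / min | target / % |
|---|---|---|
| autumn | 15.0 | 3.0 |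
| autumn | 30.0 | 4.7 |
| autumn | 50.0 | 8.4 |
| autumn | 60.0 | 8.4 |
| autumn | 80.0 | 10.6 |
| autumn | 90.0 | 13.1 |
| summer | 8.00 | 1.1 |
| summer | 12.0 | 2.6 |
| summer | 20.0 | 4.2 |
| summer | 40.0 | 7.1 |
| summer | 60.0 | 8.6 |
| summer | 90.0 | 17.5 |
| noon | 20.0 | 2.8 |
| noon | 40.0 | 5.0 |
| noon | 60.0 | 8.5 |
| noon | 80.0 | 10.8 |
| noon | 90.0 | 11.5 |

(readings scatter by 1 percentage point)

1. apparent order in free catalyst when 20% of the substrate are converted (percent change of the rate of making target for one percent more free catalyst charged)
2. apparent order in reagent when 20% of the substrate are converted (percent change of the rate of making target for one percent more reagent charged)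



Autumn and summer share substrate and reagent and differ in free catalyst. Their last readings, taken at the same time, give the exponent of the clock in catalyst as 0.697. But a scatter of 1 percentage point on 13.1% shakes that figure badly. Each run's readings, fitted through the origin, give a steadier clock: 0.00153 min⁻¹ for autumn and 0.00194 min⁻¹ for summer. So the catalyst exponent n, the percent change of the clock for one percent more catalyst, is 0.526.

Reagent is harder, since noon raises it together with substrate. Noon has more of it, and scaling the autumn clock by n to the noon catalyst concentration predicts 0.00158 min⁻¹. The noon readings give 0.00140 min⁻¹, which is slower. The objection is that this assumes first order in substrate, and a negative reagent order is hard to trust at this scatter. My own reckoning therefore commits to 0.526 for catalyst and about zero for reagent.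

The forecast gives 0.5 for free catalyst and 0.4 for reagent, noting “These runs never vary reagent independently”. It stands close to my reckoning on catalyst and apart from it on reagent.

The flask gives 0.54 for free catalyst and 0.0059 for reagent.

    2 catalyst intermediate A ⇌ resting dimer, settled at all times (K = 1.10 × 10⁷ M⁻¹)
    catalyst intermediate D → free catalyst + target (k = 77.0 min⁻¹)
    catalyst intermediate C → catalyst intermediate D (k = 1200 min⁻¹)
    substrate + catalyst intermediate A ⇌ idle complex, settled at all times (K = 150 M⁻¹)
    substrate + catalyst intermediate B ⇌ catalyst intermediate C (K = 570 M⁻¹, k = 6800 M⁻¹ min⁻¹)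
    catalyst intermediate A ⇌ catalyst intermediate B (K = 0.300, k = 97.0 min⁻¹)
    reagent + free catalyst → catalyst intermediate A (k = 5700 M⁻¹ min⁻¹)

With n, the autumn clock scaled to this flask's catalyst gives 175 min to 20% conversion, and the flask takes 172 min. There the resting dimer, the resting state, holds 85.6% of the catalyst, and the run without its binding has order 1.0 in free catalyst instead of 0.54. The flask's clock reads 0.00130 min⁻¹ at that point and 0.00138 min⁻¹ after 800 min, with reagent down to 55.3% of its charge.

All runs are simulated from invented constants, noise included.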